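**Assumption:** Lupalbigenin has no stereocentres and no stereogenic alkenes (both prenyl termini are CMe2), so it is achiral and the "single enantiomer" requirement places no demand on the route.

## Retrosynthetic overview

1. Lupalbigenin ⇒ its 7,4'-bis(MOM) ether by global acetal cleavage.
2. Key disconnection: both aryl–prenyl C(sp2)–C(sp3) bonds are cut at once, giving a 6-iodo-3'-bromo-isoflavone plus two prenylstannanes (one-pot double linear-selective Stille). This replaces the usual C3–C1' Suzuki coupling of pre-prenylated partners or O-prenylation/Claisen chemistry.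
3. The 6-iodide comes from 5-OH-directed regioselective iodination; the 3'-bromide is carried in from the arylacetic acid.
4. The only ring formed is the pyranone (C ring), by one-pot Friedel–Crafts acylation and C1 cyclisation of phloroglucinol with 3-bromo-4-hydroxyphenylacetic acid; the A and B rings come intact from the starting materials.

## Route

**Step 1**
Reactants: 1 (phloroglucinol), 2 (3-bromo-4-hydroxyphenylacetic acid)
Product: 4 (3'-bromogenistein, 3-(3-bromo-4-hydroxyphenyl)-5,7-dihydroxy-4H-chromen-4-one), formed via deoxybenzoin 3 (2-(3-bromo-4-hydroxyphenyl)-1-(2,4,6-trihydroxyphenyl)ethanone), generated in situ and not isolated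
Conditions: BF3·OEt2 (neat), 85 °C, 1.5 h; then DMF, MsCl, 50→80 °C, 2 h; aq. NaOAc work-up (one pot)
Reagents that add atoms: N,N-dimethylformamide, CN(C)C=O (supplies C2–H of the chromone); MsCl and BF3·OEt2 leave no atoms
Why: BF3-mediated Friedel–Crafts (Hoesch-type) acylation of the symmetrical phloroglucinol gives deoxybenzoin 3 with no regiochemical ambiguity, and Vilsmeier-type formylation of its activated CH2 by DMF/MsCl followed by cyclodehydration onto an ortho OH closes the isoflavone (deoxybenzoin isoflavone synthesis).

**Step 2**
Reactants: 4 (3'-bromogenistein)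
Product: 5 (3-[3-bromo-4-(methoxymethoxy)phenyl]-5-hydroxy-7-(methoxymethoxy)-4H-chromen-4-one)
Conditions: MOMCl (2.3 equiv), i-Pr2NEt, CH2Cl2/DMF, 0 °C→rt
Reagents that add atoms: chloromethyl methyl ether, COCCl
Why: Selective O-alkylation (acetal protection) of the acidic 7-OH and 4'-OH, while the 5-OH is held in a strong hydrogen bond to the C4 carbonyl and stays free.

**Step 3**
Reactants: 5
Product: 6 (3-[3-bromo-4-(methoxymethoxy)phenyl]-5-hydroxy-6-iodo-7-(methoxymethoxy)-4H-chromen-4-one)
Conditions: BnMe3N·ICl2 (1.05 equiv), CaCO3, CH2Cl2/MeOH, rt, dark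
Reagents that add atoms: benzyltrimethylammonium dichloroiodate, C[N+](C)(C)Cc1ccccc1.Cl[I-]Cl
Why: Electrophilic aromatic iodination of 5-hydroxy-7-alkoxy-chromones occurs ortho to the free chelated 5-OH, at C6 and not C8, while the bromo/alkoxy B ring is far less nucleophilic and CaCO3 scavenges HCl so the MOM ethers survive.

**Step 4 (key step)**
Reactants: 6; 7 (tributyl(3-methylbut-2-en-1-yl)stannane, prenylSnBu3, 3 equiv)
Product: 8 (5-hydroxy-7-(methoxymethoxy)-3-[4-(methoxymethoxy)-3-(3-methylbut-2-en-1-yl)phenyl]-6-(3-methylbut-2-en-1-yl)-4H-chromen-4-one)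
Conditions: Pd(PPh3)4 (10 mol %), degassed DMF, 95 °C, 16 h; aq. KF work-up
Reagents that add atoms: prenyltributylstannane, CCCC[Sn](CCCC)(CCCC)CC=C(C)C (two prenyl groups transferred)
Why: Twofold Stille (Kosugi–Migita–Stille) coupling, with oxidative addition first at C6–I and then at C3'–Br, and reductive elimination from the less hindered primary terminus of the η1/η3-prenyl–Pd species to give linear prenyl groups; the free 5-OH, chromone and MOM ethers are inert under these neutral conditions.

**Step 5**
Reactants: 8
Product: 9 (lupalbigenin, 5,7-dihydroxy-3-[4-hydroxy-3-(3-methylbut-2-en-1-yl)phenyl]-6-(3-methylbut-2-en-1-yl)-4H-chromen-4-one)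
Conditions: 3 M aq. HCl/MeOH–THF, 45 °C, 2–3 h (stop at full conversion)
Reagents that add atoms: none
Why: Acid-catalysed acetal hydrolysis removes both MOM groups under conditions mild enough that the trisubstituted prenyl alkenes neither hydrate nor cyclise onto the neighbouring phenols.

## Compound list

1 | phloroglucinol (benzene-1,3,5-triol) | Oc1cc(O)cc(O)c1 | starting material
2 | 3-bromo-4-hydroxyphenylacetic acid | OC(=O)Cc1ccc(O)c(Br)c1 | starting material
3 | 2-(3-bromo-4-hydroxyphenyl)-1-(2,4,6-trihydroxyphenyl)ethanone | O=C(Cc1ccc(O)c(Br)c1)c1c(O)cc(O)cc1O | intermediate (in situ, not isolated)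
4 | 3'-bromogenistein | Oc1ccc(-c2coc3cc(O)cc(O)c3c2=O)cc1Br | intermediate
5 | 7,4'-bis-O-MOM-3'-bromogenistein | COCOc1ccc(-c2coc3cc(OCOC)cc(O)c3c2=O)cc1Br | intermediate
6 | 7,4'-bis-O-MOM-3'-bromo-6-iodogenistein | COCOc1ccc(-c2coc3cc(OCOC)c(I)c(O)c3c2=O)cc1Br | intermediate
7 | tributyl(3-methylbut-2-en-1-yl)stannane | CCCC[Sn](CCCC)(CCCC)CC=C(C)C | starting material
8 | 7,4'-bis-O-MOM-lupalbigenin | COCOc1ccc(-c2coc3cc(OCOC)c(CC=C(C)C)c(O)c3c2=O)cc1CC=C(C)C | intermediate
9 | lupalbigenin | CC(C)=CCc1cc(-c2coc3cc(O)c(CC=C(C)C)c(O)c3c2=O)ccc1O | target

## Summary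

Total step count: 5 (step 1 is a one-pot, two-stage operation).
Longest linear sequence: 5 steps, fully linear from phloroglucinol.

Three steps most likely to fail, each with a fallback that changes the approach:

1. **Step 4, double Stille prenylation.** The C6 iodide is di-ortho-substituted and electron-rich, so protodeiodination, incomplete second coupling, or some branched (1,1-dimethylallyl) product are possible. Fallback: couple both halides with allyltributylstannane (no α/γ issue, smaller nucleophile) to the 6,3'-diallyl compound, then convert both allyl groups to prenyl by double olefin cross-metathesis with 2-methyl-2-butene (Grubbs II) before deprotection.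

2. **Step 3, C6-selective iodination.** C8 iodination or 6,8-diiodination would compete. Fallback: drop the halide at C6 and use O→C transfer instead. O-prenylate the free 5-OH of 5 (prenyl bromide, K2CO3, DMF), then run a clay-promoted (montmorillonite K10) [1,3] O→C prenyl shift, which can only deliver to C6, the sole free ortho position of O5. The 3'-prenyl is then installed by a single Stille coupling at the bromide.

3. **Step 5, acidic MOM removal.** The o-prenylphenols can cyclise to 2,2-dimethylchromans, or HCl/MeOH can add across the prenyl alkenes. Fallback: change the protecting-group strategy at step 2 to fluoride-labile silyl ethers (7,4'-bis-TBS, from TBSCl/imidazole), carry them through iodination and the neutral Stille coupling, and unmask with TBAF/AcOH at 0 °C so the prenylated product never sees acid.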